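**What to watch.** We watch the substrate. The new flasks, midnight and autumn, both stop at 2.5 min, and we want to know which species then holds most of the substrate charged.

common to all: substrate 0.25 M
- maple: partner 0.40 M; reagent 0.75 M; run made earlier
- oak: partner 0.78 M; reagent 0.75 M; run made earlier
- midnight: partner 0.650 M; reagent 0.750 M; time 2.5 min
- autumn: partner 0.330 M; reagent 0.750 M; time 2.5 min

| run | time / min | side product A / % | target / % | open intermediate / % | substrate / % |
|---|---|---|---|---|---|
| maple | 0.333 | 3 | 0 | 7 | 96 |
| maple | 0.667 | 8 | 0 | 11 | 89 |
| maple | 1.00 | 7 | 1 | 13 | 78 |
| maple | 1.33 | 10 | 1 | 12 | 75 |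
| maple | 2.00 | 18 | 3 | 15 | 59 |
| maple | 2.50 | 26 | 0 | 19 | 56 |
| oak | 0.167 | 0 | 0 | 0 | 96 |
| oak | 0.417 | 2 | 2 | 10 | 93 |
| oak | 0.667 | 5 | 0 | 6 | 87 |
| oak | 1.00 | 8 | 1 | 7 | 84 |
| oak | 1.50 | 17 | 0 | 11 | 76 |
| oak | 2.00 | 18 | 1 | 10 | 69 |
| oak | 2.50 | 25 | 3 | 11 | 61 |

(each reading ± 2 percentage points)

* which of these there is most of at the end, counted by the substrate in it, midnight (open intermediate / target / substrate / side product A)
* which of these there is most of at the end, counted by the substrate in it, autumn (open intermediate / target / substrate / side product A)
* final amount of the leader among these, as a percentage of the substrate charged, in midnight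
* final amount of the leader among these, as a percentage of the substrate charged, in autumn

- percentages count the substrate that a species holds: one side product A counts as two
- the analysis behind the earlier runs scatters by 2 percentage points, standard deviation

**Loss constant.** Maple keeps 56 % of its substrate at 2.50 min, which makes a loss of 0.232 /min. This is our loss constant, an apparent first-order constant: the natural logarithm of charged over remaining substrate, divided by the time.

**Turning time.** If the constant holds steady, maple at 1.33 min should keep 73.5 %. It reads 75 %, and a reading scatters by 2 percentage points, so we may use the constant along the run.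

**Turning partner.** Oak, with c(partner) at 0.78 M against maple's 0.40 M, gives 0.198 /min, a slower loss than maple's. That rests on a gap of 5 points between two scattered readings, so we hold the trend loosely. Reading along the line between the runs, we get 0.209 /min for midnight. Autumn, at 0.330 M, lies just beyond maple, so its 0.238 /min is a short extrapolation.

**Turning reagent.** Reagent stands at 0.75 M in maple and oak and at 0.750 M in the new flasks, so the readings say nothing of it and we hold it.

**Our reckoning.** We expect 59.3 % of substrate in midnight and 55.2 % in autumn. Both are more than the 26 % of side product A in maple, so substrate should lead.

**The forecast.** It names substrate for midnight at 60 % (range 56 % to 63 %) and substrate for autumn at 54 % (range 50 % to 58 %), holding that “More partner therefore slows substrate loss slightly”. Its figures differ a little from ours.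

**The result.** Substrate leads in midnight at 59.5 % and in autumn at 55.5 %, which in autumn is a loss constant of 0.235 /min.

    open intermediate + second intermediate ⇌ target (K = 2.70 /M, k = 0.0520 /M/s)
    2 second intermediate → homo product (k = 0.0170 /M/s)
    reagent + partner → second intermediate (k = 0.00670 /M/s)
    substrate + reagent → open intermediate (k = 0.00430 /M/s)
    second intermediate → side product B (k = 0.00300 /s)
    substrate + open intermediate → side product A (k = 0.0480 /M/s)

In autumn at 0.949 min, substrate goes by reagent to open intermediate 2.1 times as fast as it goes with open intermediate to side product A. Autumn left until 6.0 min has lost that lead: the constant gives 24.4 % of substrate, that flask holds 25.3 %, and side product A leads it at 56.2 %.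

The runs come from a simulation on assumed constants, noise included.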